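## The problem

Compound 22 is a linear prodelphinidin: three (2R,3R)-epigallocatechin units, each upper unit bonded through C4 to C8 of the unit below, with a galloyl ester on O3 of the middle unit. It holds eight stereocentres: C2 and C3 of every unit, and C4 of the middle and top units. In each unit the C2 aryl group and the C3 oxygen are cis, and both C4–aryl bonds are trans to the neighbouring C3 oxygen (4β). Inside a flavan ring the α-oriented C2 aryl and C3 oxygen steer attack on a C4 cation to the β face, so C4 can be controlled by C2 and C3 of its own unit, whereas C2 and C3 themselves must come from the chiral pool or from a catalyst. Ring A of each unit offers two nucleophilic carbons, C6 and C8; only C8 may be used, and the middle unit has to be joined at both C4 and C8. The molecule has eighteen phenols (three pyrogallol B rings and a gallate, all oxidised easily under base), C2 centres that epimerise under base, an ester that can hydrolyse or migrate, and interflavan bonds that cleave under acid once ring A is unprotected. Benzyl ethers and a neutral final hydrogenolysis answer these constraints. The feature that makes the key step possible is ring A of the top unit (C4a, C5–C8, C8a): it bears no carbon substituent except C4 and is a symmetrical 1,3,5-trioxygenated ring in which C4a and the O1-bearing C8a are adjacent, so C4–C4a and O1–C2 can both be drawn from phloroglucinol.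

## Retrosynthesis

**22 from 21.** The seventeen O–benzyl bonds of 21 are cut last. The cut is preferred to any late acylation or glycoside-type coupling on free polyphenols because hydrogenolysis is neutral and leaves the ester, the interflavan bonds and all stereocentres alone. The two phenols of the top ring A and the top C3 hydroxyl are already free in 21, so nothing else is asked of the last step.

**21 from 18 and 19 (key disconnection).** In the top unit, C4–C4a and O1–C2 are cut, which removes the whole of ring A as phloroglucinol 19 and leaves the epoxy carbinol 18. The neighbouring cut, the interflavan bond C4(top)–C8(middle), would need a second fully protected epigallocatechin electrophile and brings a C6/C8 question on a dimer. The chosen cut takes ring A from an achiral, symmetrical commodity and places the C2/C3 problem in a catalyst-made cis-epoxide. The forward reaction must ionise the carbinol before the epoxide, alkylate 19 at carbon, close ring C by 6-endo opening with inversion at C2, and end with the C4 aryl trans to O3. The first C–C bond is formed under open-chain control and is expected to favour the wrong face, because the cis-aryl group of the epoxide covers the face that must be attacked. C4 therefore has to be corrected by acid-reversible re-closure of the C4–C4a bond under ring control. This is the weak point of the plan and is treated as such below.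

**18 from 17.** The carbinol C–H bond is cut back to the aryl ketone 17. A free carbinol on a 2,4,6-trioxygenated ring would not survive desilylation and esterification and could not be told apart from the middle-unit 3-hydroxyl; the ketone solves both and is reduced only immediately before the key step. Either carbinol epimer serves.

**17 from 15 and 16, and 15 from 14.** The ester C–O bond is cut to the alcohol 15 and protected gallic acid 16, and 15 comes from the silyl ether 14. The gallate has to enter after the organolithium step, and the silyl group marks the one oxygen that will carry it.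

**14 from 7 and 12.** The bond between C8 of the middle unit and the carbonyl carbon is cut to the aryl bromide 7, used as its lithio derivative 13, and the cis-glycidic N-methoxy-N-methylamide 12. A Friedel–Crafts acylation of a debrominated dimer would face three open ring A positions and acid. The bromine, placed on the monomer, fixes the site and earlier serves as a capping group. The step requires clean halogen–lithium exchange on a large polyether and a single addition to the amide.

**12 from 8.** The amide 12 comes from ester 11, whose two epoxide C–O bonds are cut to the (Z)-cinnamate 10. This is made from aldehyde 9 and hence from 3,4,5-trihydroxybenzaldehyde 8. Both future top-unit stereocentres, C2 and C3, are thus set in one catalytic epoxidation on a small molecule.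

**7 from 5 and 6.** The interflavan bond C4(middle)–C8(lower) is cut to the capped C4 electrophile 5 and the nucleophile 6. Substrate control gives 4β in the epi series, and C8 of a 5,7-dialkoxyflavan is the more reactive site. Building either unit de novo would cost many more steps (see the alternatives).

**5 and 6 from 1.** Both monomers derive from (−)-epigallocatechin 1 through the pentabenzyl ether 2. Silylation, C8 bromination and C4 oxidation lead to 5 (via 3 and 4); O3 benzylation gives 6. Four stereocentres of 22 are thereby taken from the chiral pool.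

## Roads not taken

Alternative 1: The cut is through ring A of the lower unit (C4a–C8a, C5–C6, C7–C8), which also opens its ring C. In the forward step RhCl(PPh3)3 would cyclotrimerise the diyne A2 with benzyloxyacetylene A3 to give the benzylated dimer gallate A1. Its merit is that the middle unit is attached to C8 of the lower unit by construction, so no C6/C8 selectivity is needed and the lower unit does not depend on 1. On this point it is better than the chosen plan, which can only set the known C8 preference of the coupling 5 + 6 against it. Its weak points are several: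
- A2 carries two ynol ethers, which are sensitive to acid and heat, in a molecule that already holds the gallate.
- The tether does not control the orientation in which A3 inserts, so 5,7- and 5,6-oxygenation patterns can both form, and A3 can trimerise with itself.
- The lower-unit stereocentres would have to be made de novo in the tether.
- A1 has no handle at C8 of the middle unit, so the top unit would still need a selective functionalisation among three open ring A positions.

The chosen plan reaches the same skeleton as 7, with the bromine in place, in six steps from 1.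

Alternative 2: The cut is O1–C8a of the middle unit. In the forward step Pd(OAc)2, a bulky biaryl di-tert-butylphosphine and Cs2CO3 would couple the benzylic hydroxyl of the bromo alcohol A5 with its aryl bromide to give the silylated dimer A4. The reaction type is established for chromans, keeps the C2 configuration and uses no acid. It would also allow either C4 configuration, which the substrate-controlled coupling of the chosen plan cannot offer. For this target that freedom is not needed, and the costs are high:
- A5 is an open-chain array of three contiguous stereocentres bearing the whole lower unit, which must be built by acyclic control instead of being taken from 1.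
- The alkoxide on divalent palladium of a secondary benzylic alcohol can undergo β-hydride elimination to the ketone in competition with C–O reductive elimination.
- A4 is 7 without its bromine, so a regioselective bromination of a dimer would still be required.

The chosen plan obtains 7 directly.

Alternative 3: The cut is O1–C2 of the middle unit at the C–H oxidation level. In the forward step Ag2O would dehydrogenate the 4-hydroxy-3,5-bis(benzyloxy)benzyl group of the phenol A7, and the C8a phenol would add to the resulting electrophilic benzylic carbon to give A6. The step is mild and needs no leaving group at C2; in that respect it is more economical than any epoxide- or halide-based closure. Its weak points for this target are: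
- The addition is reversible and product-controlled and should favour the 2,3-trans arrangement, whereas 22 needs 2,3-cis.
- One B-ring phenol and one A-ring phenol must be kept free among ten benzyl ethers.
- The electron-rich ring A phenol may itself be oxidised at C4.
- A6 carries a free phenol next to the free 3-hydroxyl, so the gallate could not be placed without further protection.
- The top unit is again left unsolved.

The chosen plan takes the C2 configuration of the middle unit unchanged from 1.

Key step: step 15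

Remarks on the chemistry (assumptions):
- The carbinol carbon of 18 is expected as a mixture of epimers. Both ionise to the same cation, so this centre is left open in the SMILES of 18.
- The sense of induction in step 9 is assigned by analogy with cis-cinnamate esters, for which the (R,R) catalyst gives the (2R,3R) glycidate.
- 3,4,5-Tris(benzyloxy)benzoic acid 16 is taken as a purchased building block.
- TBS = tert-butyldimethylsilyl; Bn = benzyl.

## Route

Step 1
Reactants: 1 (−)-epigallocatechin
Product: 2 5,7,3',4',5'-penta-O-benzyl-(−)-epigallocatechin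
Conditions: BnBr, K2CO3, DMF, −10 °C → rt, argon
Reagents that add atoms: benzyl bromide, BrCc1ccccc1
Why: Williamson etherification of the five phenols; K2CO3 does not deprotonate the C3 alcohol, and low temperature under argon limits C-benzylation and base-induced opening of ring C that would epimerise C2.

Step 2
Reactants: 2 5,7,3',4',5'-penta-O-benzyl-(−)-epigallocatechin
Product: 3 3-O-TBS-penta-O-benzyl-epigallocatechin
Conditions: TBSCl, imidazole, DMF, rt
Reagents that add atoms: tert-butyldimethylsilyl chloride, CC(C)(C)[Si](C)(C)Cl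
Why: Silylation of the only free hydroxyl; the silyl ether withstands the later Lewis acid and halogen–lithium exchange and marks O3 of the future middle unit for the gallate.

Step 3
Reactants: 3 3-O-TBS-penta-O-benzyl-epigallocatechin
Product: 4 8-bromo-3-O-TBS-penta-O-benzyl-epigallocatechin
Conditions: N-bromosuccinimide (1.0 equiv), CH2Cl2, −78 → 0 °C
Reagents that add atoms: N-bromosuccinimide, O=C1CCC(=O)N1Br
Why: Electrophilic aromatic bromination; in 5,7-dialkoxyflavans C8 (ortho to O1 and the 7-ether, para to the 5-ether) is the more reactive ring A position, and one equivalent at low temperature should stop at the monobromide, which later serves as capping group and lithiation site.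

Step 4
Reactants: 4 8-bromo-3-O-TBS-penta-O-benzyl-epigallocatechin
Product: 5 8-bromo-4β-(2-ethoxyethoxy)-3-O-TBS-penta-O-benzyl-epigallocatechin
Conditions: DDQ, 2-ethoxyethanol, CH2Cl2, rt
Reagents that add atoms: 2-ethoxyethanol, CCOCCO
Why: DDQ abstracts hydride from C4, benzylic to the trioxygenated ring A, and the alcohol captures the cation anti to the C3 silyloxy and C2 aryl groups (benzylic oxidation with alcohol capture); the new C4 centre is ionised again in step 6, so its configuration is immaterial.

Step 5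
Reactants: 2 5,7,3',4',5'-penta-O-benzyl-(−)-epigallocatechin
Product: 6 3,5,7,3',4',5'-hexa-O-benzyl-(−)-epigallocatechin
Conditions: NaH, BnBr, Bu4NI (cat.), DMF, 0 °C → rt
Reagents that add atoms: benzyl bromide, BrCc1ccccc1
Why: Williamson etherification of the secondary alkoxide; gives the fully protected nucleophile whose O3 benzyl group falls in the final hydrogenolysis.

Step 6
Reactants: 5 8-bromo-4β-(2-ethoxyethoxy)-3-O-TBS-penta-O-benzyl-epigallocatechin; 6 3,5,7,3',4',5'-hexa-O-benzyl-(−)-epigallocatechin
Product: 7 8-bromo-3-O-TBS dimer, (8-bromo-3-O-TBS-penta-O-benzyl-epigallocatechin)-(4β→8)-(hexa-O-benzyl-epigallocatechin)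
Conditions: BF3·OEt2, CH2Cl2, −78 → −30 °C, 6 in 2.5-fold excess
Reagents that add atoms: none
Why: Lewis-acid Friedel–Crafts coupling of a flavan C4 cation with C8 of a 5,7-dialkoxyflavan, the standard entry to 4→8 proanthocyanidins; attack occurs on the β face, anti to the α-oriented C3 silyloxy and C2 aryl groups, which sets C4 of the middle unit trans to O3. Bromine at C8 of 5 prevents its self-condensation, and C8 of 6 reacts in preference to C6.

Step 7
Reactants: 8 3,4,5-trihydroxybenzaldehyde
Product: 9 3,4,5-tris(benzyloxy)benzaldehyde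
Conditions: BnBr, K2CO3, DMF, 60 °C
Reagents that add atoms: benzyl bromide, BrCc1ccccc1
Why: Williamson etherification of the three phenols; the aldehyde is untouched.

Step 8
Reactants: 9 3,4,5-tris(benzyloxy)benzaldehyde
Product: 10 methyl (Z)-3-[3,4,5-tris(benzyloxy)phenyl]prop-2-enoate
Conditions: (CF3CH2O)2P(O)CH2CO2Me, KN(SiMe3)2, 18-crown-6, THF, −78 °C
Reagents that add atoms: methyl bis(2,2,2-trifluoroethyl)phosphonoacetate, COC(=O)CP(=O)(OCC(F)(F)F)OCC(F)(F)F
Why: Still–Gennari olefination; the electron-poor phosphonate under dissociating conditions eliminates from the kinetic adduct and gives the (Z)-ester needed for a cis-epoxide.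

Step 9
Reactants: 10 methyl (Z)-3-[3,4,5-tris(benzyloxy)phenyl]prop-2-enoate
Product: 11 methyl (2S,3S)-3-[3,4,5-tris(benzyloxy)phenyl]oxirane-2-carboxylate
Conditions: (S,S)-(salen)MnCl [(S,S)-N,N'-bis(3,5-di-tert-butylsalicylidene)cyclohexane-1,2-diaminomanganese chloride, C36H52ClMnN2O2] (cat.), 4-phenylpyridine N-oxide, aq. NaOCl (pH 11.3), CH2Cl2, 0 °C
Reagents that add atoms: sodium hypochlorite, [Na+].[O-]Cl
Why: Jacobsen epoxidation, for which cis-cinnamate esters are among the best substrates; the (S,S) catalyst should deliver the (2S,3S) cis-epoxide and so set both future top-unit centres (C2 and C3) under catalyst control, and the N-oxide additive suppresses leakage to the trans-epoxide.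

Step 10
Reactants: 11 methyl (2S,3S)-3-[3,4,5-tris(benzyloxy)phenyl]oxirane-2-carboxylate
Product: 12 (2S,3S)-N-methoxy-N-methyl-3-[3,4,5-tris(benzyloxy)phenyl]oxirane-2-carboxamide
Conditions: MeNH(OMe)·HCl, i-PrMgCl, THF, −20 °C
Reagents that add atoms: N,O-dimethylhydroxylamine hydrochloride, CNOC.Cl
Why: Aminolysis of the ester by the chloromagnesium amide of N,O-dimethylhydroxylamine at low temperature (Weinreb amide formation); the epoxide carbons are not involved and keep their configuration.

Step 11
Reactants: 7 8-bromo-3-O-TBS dimer; 12 (2S,3S)-N-methoxy-N-methyl-3-[3,4,5-tris(benzyloxy)phenyl]oxirane-2-carboxamide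
Product: 14 C8 epoxy ketone of the dimer (3-O-TBS), via 8-lithio dimer 13 (not isolated)
Conditions: t-BuLi (2.1 equiv), THF, −78 °C; then 12, −78 → −40 °C; aq. NH4Cl
Reagents that add atoms: none
Why: Bromine–lithium exchange on the aryl bromide is fast at −78 °C (the second equivalent of t-BuLi destroys t-BuBr), and the aryllithium adds once to the N-methoxy-N-methylamide because the chelated tetrahedral adduct survives until work-up (Weinreb ketone synthesis); exchange and addition at C8 of an 8-bromo-3-O-silyl flavan are precedented on the monomer.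

Step 12
Reactants: 14 C8 epoxy ketone of the dimer (3-O-TBS)
Product: 15 C8 epoxy ketone of the dimer with free 3-OH on the middle unit
Conditions: Bu4NF, AcOH, THF, 0 °C → rt
Reagents that add atoms: none
Why: Fluoride cleavage of the silyl ether, buffered with acetic acid so that the epoxy ketone is not exposed to a basic alkoxide; it frees O3 of the middle unit as the only hydroxyl.

Step 13
Reactants: 15 C8 epoxy ketone of the dimer with free 3-OH on the middle unit; 16 3,4,5-tris(benzyloxy)benzoic acid
Product: 17 C8 epoxy ketone of the dimer 3-O-gallate (benzylated)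
Conditions: EDC·HCl, DMAP, CH2Cl2, rt
Reagents that add atoms: none
Why: Steglich-type esterification; acylation of the axial, flanked 3-hydroxyl of an upper flavan unit by protected gallic acid is well precedented in this class, and no other hydroxyl is present.

Step 14
Reactants: 17 C8 epoxy ketone of the dimer 3-O-gallate (benzylated)
Product: 18 C8 epoxy carbinol of the dimer 3-O-gallate (both carbinol epimers)
Conditions: NaBH4, CeCl3·7H2O, THF–MeOH, −40 → 0 °C; neutral work-up, used crude
Reagents that add atoms: none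
Why: Luche-type 1,2-reduction of the aryl ketone, which is activated by the α-epoxide; the aryl ester and the epoxide are inert to NaBH4 at low temperature. Both epimers are acceptable because the centre is ionised in step 15, and the labile carbinol is not chromatographed on acidic silica.

Step 15
Reactants: 18 C8 epoxy carbinol of the dimer 3-O-gallate (both carbinol epimers); 19 phloroglucinol
Product: 21 benzylated trimer (top ring A and top 3-OH free), via open-chain phloroglucinol adduct 20 (not isolated)
Conditions: 19 (5 equiv), (+)-camphor-10-sulfonic acid (0.3 equiv), THF–CH2Cl2 1:3, −20 °C → rt, then kept at rt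
Reagents that add atoms: none
Why: Proposed new method: the sulfonic acid should ionise the C4 carbinol of 18 to a benzylic cation delocalised into the 2,4,6-trioxygenated ring A of the middle unit, 19 should capture it through carbon (Friedel–Crafts alkylation, C4–C4a) to give 20, and the hydroxyl ortho to the new bond should then open the acid-activated cis-epoxide at the benzylic carbon C2 (O1–C2), closing ring C of the top unit in a 6-endo-tet mode. The closest known reactions are the acid capture of flavan-4-yl cations by phloroglucinol and the acid-catalysed 6-endo cyclisation of 2-hydroxyaryl-substituted aryl epoxides to flavan-3-ols; their union in one flask on an epoxy carbinol is new. C2 is set by inversion at the epoxide carbon, so the cis-epoxide gives the 2,3-cis relationship, and C3 is carried unchanged from 12. C4 is not expected to be set correctly in the first bond formation, because in the A(1,3)-minimised conformer of the cation the cis-aryl group of the epoxide covers the face that must be attacked. It should be set instead by re-closure: a phloroglucinol ring with free hydroxyls is protonated at carbon far more readily than the benzylated rings, so ipso-protonation should reopen only the C4–C4a bond (in 20 and in the annulated product), and the tethered cation can re-close only from the C2 side with H3 eclipsing the middle-unit aryl group, which is the 3,4-trans arrangement. The step further needs ionisation of the carbinol before the epoxide (a 2,4,6-trioxygenated ring against a 3,4,5-trioxygenated one whose meta oxygens do not donate), C- over O-alkylation (O-alkylation by so stable a cation is reversible) and 6-endo over 5-exo opening (C2 is benzylic). The excess of 19 suppresses capture of a second cation by the product and shortens the lifetime of the epoxycarbinyl cation.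

Step 16
Reactants: 21 benzylated trimer (top ring A and top 3-OH free)
Product: 22 epigallocatechin-(4β→8)-epigallocatechin 3-O-gallate-(4β→8)-epigallocatechin
Conditions: H2 (1 atm), Pd(OH)2/C, THF–MeOH–H2O, rt
Reagents that add atoms: none
Why: Hydrogenolysis of sixteen aryl benzyl ethers and one alkyl benzyl ether under neutral conditions, standard for benzylated proanthocyanidin gallates; the ester, the interflavan bonds and all stereocentres are untouched.

## Compound list

1 | (−)-epigallocatechin, (2R,3R)-2-(3,4,5-trihydroxyphenyl)chromane-3,5,7-triol | O[C@@H]1Cc2c(O)cc(O)cc2O[C@@H]1c1cc(O)c(O)c(O)c1 | starting material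

2 | 5,7,3',4',5'-penta-O-benzyl-(−)-epigallocatechin (free 3-OH) | O[C@@H]1Cc2c(OCc9ccccc9)cc(OCc9ccccc9)cc2O[C@@H]1c8cc(OCc9ccccc9)c(OCc9ccccc9)c(OCc9ccccc9)c8 | intermediate

3 | 3-O-(tert-butyldimethylsilyl)-5,7,3',4',5'-penta-O-benzyl-(−)-epigallocatechin | CC(C)(C)[Si](C)(C)O[C@@H]1Cc2c(OCc9ccccc9)cc(OCc9ccccc9)cc2O[C@@H]1c8cc(OCc9ccccc9)c(OCc9ccccc9)c(OCc9ccccc9)c8 | intermediate

4 | 8-bromo-3-O-TBS-5,7,3',4',5'-penta-O-benzyl-(−)-epigallocatechin | CC(C)(C)[Si](C)(C)O[C@@H]1Cc2c(OCc9ccccc9)cc(OCc9ccccc9)c(Br)c2O[C@@H]1c8cc(OCc9ccccc9)c(OCc9ccccc9)c(OCc9ccccc9)c8 | intermediate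

5 | 8-bromo-4β-(2-ethoxyethoxy)-3-O-TBS-5,7,3',4',5'-penta-O-benzyl-(−)-epigallocatechin (C4 ether trans to O3) | CC(C)(C)[Si](C)(C)O[C@@H]1[C@@H](OCCOCC)c2c(OCc9ccccc9)cc(OCc9ccccc9)c(Br)c2O[C@@H]1c8cc(OCc9ccccc9)c(OCc9ccccc9)c(OCc9ccccc9)c8 | intermediate

6 | 3,5,7,3',4',5'-hexa-O-benzyl-(−)-epigallocatechin | C(c9ccccc9)O[C@@H]1Cc2c(OCc9ccccc9)cc(OCc9ccccc9)cc2O[C@@H]1c8cc(OCc9ccccc9)c(OCc9ccccc9)c(OCc9ccccc9)c8 | intermediate

7 | (8-bromo-3-O-TBS-5,7,3',4',5'-penta-O-benzyl-epigallocatechin)-(4β→8)-(3,5,7,3',4',5'-hexa-O-benzyl-epigallocatechin) | CC(C)(C)[Si](C)(C)O[C@@H]1[C@@H](c2c(OCc9ccccc9)cc(OCc9ccccc9)c3c2O[C@H](c8cc(OCc9ccccc9)c(OCc9ccccc9)c(OCc9ccccc9)c8)[C@H](OCc9ccccc9)C3)c4c(OCc9ccccc9)cc(OCc9ccccc9)c(Br)c4O[C@@H]1c8cc(OCc9ccccc9)c(OCc9ccccc9)c(OCc9ccccc9)c8 | intermediate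

8 | 3,4,5-trihydroxybenzaldehyde | O=Cc1cc(O)c(O)c(O)c1 | starting material

9 | 3,4,5-tris(benzyloxy)benzaldehyde | O=Cc8cc(OCc9ccccc9)c(OCc9ccccc9)c(OCc9ccccc9)c8 | intermediate

10 | methyl (Z)-3-[3,4,5-tris(benzyloxy)phenyl]prop-2-enoate | COC(=O)/C=C\c8cc(OCc9ccccc9)c(OCc9ccccc9)c(OCc9ccccc9)c8 | intermediate

11 | methyl (2S,3S)-3-[3,4,5-tris(benzyloxy)phenyl]oxirane-2-carboxylate (cis-epoxide) | COC(=O)[C@H]1O[C@H]1c8cc(OCc9ccccc9)c(OCc9ccccc9)c(OCc9ccccc9)c8 | intermediate

12 | (2S,3S)-N-methoxy-N-methyl-3-[3,4,5-tris(benzyloxy)phenyl]oxirane-2-carboxamide (cis-epoxide) | CON(C)C(=O)[C@H]1O[C@H]1c8cc(OCc9ccccc9)c(OCc9ccccc9)c(OCc9ccccc9)c8 | intermediate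

13 | 8-lithio analogue of 7 (lithium in place of bromine at C8 of the upper unit) | CC(C)(C)[Si](C)(C)O[C@@H]1[C@@H](c2c(OCc9ccccc9)cc(OCc9ccccc9)c3c2O[C@H](c8cc(OCc9ccccc9)c(OCc9ccccc9)c(OCc9ccccc9)c8)[C@H](OCc9ccccc9)C3)c4c(OCc9ccccc9)cc(OCc9ccccc9)c([Li])c4O[C@@H]1c8cc(OCc9ccccc9)c(OCc9ccccc9)c(OCc9ccccc9)c8 | intermediate (not isolated)

14 | analogue of 7 carrying at C8 of the upper unit the (2S,3S)-3-[3,4,5-tris(benzyloxy)phenyl]oxirane-2-carbonyl group in place of bromine | CC(C)(C)[Si](C)(C)O[C@@H]1[C@@H](c2c(OCc9ccccc9)cc(OCc9ccccc9)c3c2O[C@H](c8cc(OCc9ccccc9)c(OCc9ccccc9)c(OCc9ccccc9)c8)[C@H](OCc9ccccc9)C3)c4c(OCc9ccccc9)cc(OCc9ccccc9)c(C(=O)[C@H]6O[C@H]6c8cc(OCc9ccccc9)c(OCc9ccccc9)c(OCc9ccccc9)c8)c4O[C@@H]1c8cc(OCc9ccccc9)c(OCc9ccccc9)c(OCc9ccccc9)c8 | intermediate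

15 | 14 without the silyl group (free 3-OH on the upper unit) | O[C@@H]1[C@@H](c2c(OCc9ccccc9)cc(OCc9ccccc9)c3c2O[C@H](c8cc(OCc9ccccc9)c(OCc9ccccc9)c(OCc9ccccc9)c8)[C@H](OCc9ccccc9)C3)c4c(OCc9ccccc9)cc(OCc9ccccc9)c(C(=O)[C@H]6O[C@H]6c8cc(OCc9ccccc9)c(OCc9ccccc9)c(OCc9ccccc9)c8)c4O[C@@H]1c8cc(OCc9ccccc9)c(OCc9ccccc9)c(OCc9ccccc9)c8 | intermediate

16 | 3,4,5-tris(benzyloxy)benzoic acid | OC(=O)c8cc(OCc9ccccc9)c(OCc9ccccc9)c(OCc9ccccc9)c8 | starting material

17 | 3-O-[3,4,5-tris(benzyloxy)benzoyl] ester of 15 | O=C(O[C@@H]1[C@@H](c2c(OCc9ccccc9)cc(OCc9ccccc9)c3c2O[C@H](c8cc(OCc9ccccc9)c(OCc9ccccc9)c(OCc9ccccc9)c8)[C@H](OCc9ccccc9)C3)c4c(OCc9ccccc9)cc(OCc9ccccc9)c(C(=O)[C@H]6O[C@H]6c8cc(OCc9ccccc9)c(OCc9ccccc9)c(OCc9ccccc9)c8)c4O[C@@H]1c8cc(OCc9ccccc9)c(OCc9ccccc9)c(OCc9ccccc9)c8)c8cc(OCc9ccccc9)c(OCc9ccccc9)c(OCc9ccccc9)c8 | intermediate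

18 | carbinol from 17: C8 of the middle unit carries hydroxy[(2R,3S)-3-[3,4,5-tris(benzyloxy)phenyl]oxiran-2-yl]methyl (cis-epoxide; both carbinol epimers) | O=C(O[C@@H]1[C@@H](c2c(OCc9ccccc9)cc(OCc9ccccc9)c3c2O[C@H](c8cc(OCc9ccccc9)c(OCc9ccccc9)c(OCc9ccccc9)c8)[C@H](OCc9ccccc9)C3)c4c(OCc9ccccc9)cc(OCc9ccccc9)c(C(O)[C@H]6O[C@H]6c8cc(OCc9ccccc9)c(OCc9ccccc9)c(OCc9ccccc9)c8)c4O[C@@H]1c8cc(OCc9ccccc9)c(OCc9ccccc9)c(OCc9ccccc9)c8)c8cc(OCc9ccccc9)c(OCc9ccccc9)c(OCc9ccccc9)c8 | intermediate

19 | phloroglucinol (benzene-1,3,5-triol) | Oc1cc(O)cc(O)c1 | starting material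

20 | 18 with a 2,4,6-trihydroxyphenyl group in place of the carbinol hydroxyl (C4 epimer that leads to 21; epoxide intact) | O=C(O[C@@H]1[C@@H](c2c(OCc9ccccc9)cc(OCc9ccccc9)c3c2O[C@H](c8cc(OCc9ccccc9)c(OCc9ccccc9)c(OCc9ccccc9)c8)[C@H](OCc9ccccc9)C3)c4c(OCc9ccccc9)cc(OCc9ccccc9)c([C@@H](c7c(O)cc(O)cc7O)[C@H]6O[C@H]6c8cc(OCc9ccccc9)c(OCc9ccccc9)c(OCc9ccccc9)c8)c4O[C@@H]1c8cc(OCc9ccccc9)c(OCc9ccccc9)c(OCc9ccccc9)c8)c8cc(OCc9ccccc9)c(OCc9ccccc9)c(OCc9ccccc9)c8 | intermediate (not isolated)

21 | (3',4',5'-tri-O-benzyl-epigallocatechin)-(4β→8)-[5,7,3',4',5'-penta-O-benzyl-epigallocatechin 3-O-(3,4,5-tri-O-benzylgallate)]-(4β→8)-(3,5,7,3',4',5'-hexa-O-benzyl-epigallocatechin); top ring A phenols and top 3-OH free | O=C(O[C@@H]1[C@@H](c2c(OCc9ccccc9)cc(OCc9ccccc9)c3c2O[C@H](c8cc(OCc9ccccc9)c(OCc9ccccc9)c(OCc9ccccc9)c8)[C@H](OCc9ccccc9)C3)c4c(OCc9ccccc9)cc(OCc9ccccc9)c([C@H]6c7c(O)cc(O)cc7O[C@H](c8cc(OCc9ccccc9)c(OCc9ccccc9)c(OCc9ccccc9)c8)[C@@H]6O)c4O[C@@H]1c8cc(OCc9ccccc9)c(OCc9ccccc9)c(OCc9ccccc9)c8)c8cc(OCc9ccccc9)c(OCc9ccccc9)c(OCc9ccccc9)c8 | intermediate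

22 | (−)-epigallocatechin-(4β→8)-(−)-epigallocatechin 3-O-gallate-(4β→8)-(−)-epigallocatechin | O=C(O[C@@H]1[C@@H](c2c(O)cc(O)c3c2O[C@H](c2cc(O)c(O)c(O)c2)[C@H](O)C3)c2c(O)cc(O)c([C@H]3c4c(O)cc(O)cc4O[C@H](c4cc(O)c(O)c(O)c4)[C@@H]3O)c2O[C@@H]1c1cc(O)c(O)c(O)c1)c1cc(O)c(O)c(O)c1 | target

## Step count and least certain steps

Total: 16 steps. Longest linear sequence: 11 steps (1, 2, 3, 4, 6, 11, 12, 13, 14, 15, 16).

**Step 15 (key step, proposed new method).** The most likely failure is poor facial selectivity at C4. The first C–C bond forms under open-chain control, anti to the cis-aryl group of the epoxide, which after closure leads to the 3,4-cis series, and the corrective re-opening and re-closure of C4–C4a may be too slow under an acid mild enough to spare the other interflavan bonds. Further risks are rearrangement of the epoxycarbinyl cation, activation of the epoxide before the carbinol (which would give the annulation in the reverse orientation) and 5-exo closure. The fallback is the established chain extension, which sets out from 7 and returns at 22. Bromine–lithium exchange on 7 and protonation give the debrominated dimer silyl ether F1. Desilylation with Bu4NF gives the dimer alcohol F2, and esterification with 16 gives the dimer gallate F3. F3, in excess, is coupled with the capped electrophile 5 under BF3·OEt2 at −78 °C, where attack anti to the C3 and C2 substituents of the cyclic cation gives the 4β trimer F4. Desilylation gives the trimer alcohol F5, and hydrogenolysis of F5 over Pd(OH)2/C with triethylamine removes the benzyl groups and the capping bromine to give 22.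

**Step 11.** Steric shielding of the C8 anion by O1 and the 7-benzyloxy group, together with protonation of the aryllithium by benzylic hydrogens, may lead to incomplete acylation; attack at the epoxide is a lesser risk. The fallback sets out from 11 and 7 and returns at 14. Reduction of 11 with i-Bu2AlH at −78 °C gives the cis-epoxy aldehyde F6. The aryllithium 13 adds to this far more electrophilic carbonyl to give the silylated carbinol F7, and Dess–Martin oxidation of F7 gives 14.

**Step 9.** Loss of cis geometry through the radical intermediate, which the electron-rich aryl group stabilises, and lower enantioselectivity with the bulky 3,5-bis(benzyloxy) pattern are possible, as is ring chlorination. The fallback sets out from 10 and returns at 12. Reduction with i-Bu2AlH gives the (Z)-allylic alcohol F8. Sharpless epoxidation (Ti(Oi-Pr)4, D-(−)-diethyl tartrate, t-BuOOH) gives the cis-epoxy alcohol F9. Oxidation with TEMPO and PhI(OAc)2 in aqueous acetonitrile gives the glycidic acid F10, which is coupled with N,O-dimethylhydroxylamine (EDC·HCl) to give 12.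

**Step 10.** Opening of the benzylic epoxide by chloride under magnesium activation may compete with aminolysis. The fallback sets out from 11 and returns at 12. Saponification with KOH in ethanol at 0 °C gives the potassium glycidate F11, which is coupled directly with N,O-dimethylhydroxylamine hydrochloride and EDC·HCl to give 12.

**Step 16.** Incomplete cleavage among seventeen benzyl groups (partly deprotected intermediates adsorb on the catalyst) and hydrogenolysis of the benzylic C2–O1 bonds on long exposure are the risks. The fallback sets out from 21 and returns at 22 without new isolated compounds: Lewis-acid debenzylation with BCl3 and pentamethylbenzene as cation scavenger in CH2Cl2 at −78 °C.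

## Further compounds

F1 | step 15 | (3-O-TBS-5,7,3',4',5'-penta-O-benzyl-epigallocatechin)-(4β→8)-(3,5,7,3',4',5'-hexa-O-benzyl-epigallocatechin) | CC(C)(C)[Si](C)(C)O[C@@H]1[C@@H](c2c(OCc9ccccc9)cc(OCc9ccccc9)c3c2O[C@H](c8cc(OCc9ccccc9)c(OCc9ccccc9)c(OCc9ccccc9)c8)[C@H](OCc9ccccc9)C3)c4c(OCc9ccccc9)cc(OCc9ccccc9)cc4O[C@@H]1c8cc(OCc9ccccc9)c(OCc9ccccc9)c(OCc9ccccc9)c8

F2 | step 15 | (5,7,3',4',5'-penta-O-benzyl-epigallocatechin)-(4β→8)-(3,5,7,3',4',5'-hexa-O-benzyl-epigallocatechin), free 3-OH on the upper unit | O[C@@H]1[C@@H](c2c(OCc9ccccc9)cc(OCc9ccccc9)c3c2O[C@H](c8cc(OCc9ccccc9)c(OCc9ccccc9)c(OCc9ccccc9)c8)[C@H](OCc9ccccc9)C3)c4c(OCc9ccccc9)cc(OCc9ccccc9)cc4O[C@@H]1c8cc(OCc9ccccc9)c(OCc9ccccc9)c(OCc9ccccc9)c8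

F3 | step 15 | 3-O-[3,4,5-tris(benzyloxy)benzoyl] ester of F2 | O=C(O[C@@H]1[C@@H](c2c(OCc9ccccc9)cc(OCc9ccccc9)c3c2O[C@H](c8cc(OCc9ccccc9)c(OCc9ccccc9)c(OCc9ccccc9)c8)[C@H](OCc9ccccc9)C3)c4c(OCc9ccccc9)cc(OCc9ccccc9)cc4O[C@@H]1c8cc(OCc9ccccc9)c(OCc9ccccc9)c(OCc9ccccc9)c8)c8cc(OCc9ccccc9)c(OCc9ccccc9)c(OCc9ccccc9)c8

F4 | step 15 | (8-bromo-3-O-TBS-penta-O-benzyl-epigallocatechin)-(4β→8)-[penta-O-benzyl-epigallocatechin 3-O-(tri-O-benzylgallate)]-(4β→8)-(hexa-O-benzyl-epigallocatechin) | O=C(O[C@@H]1[C@@H](c2c(OCc9ccccc9)cc(OCc9ccccc9)c3c2O[C@H](c8cc(OCc9ccccc9)c(OCc9ccccc9)c(OCc9ccccc9)c8)[C@H](OCc9ccccc9)C3)c4c(OCc9ccccc9)cc(OCc9ccccc9)c([C@H]6c7c(OCc9ccccc9)cc(OCc9ccccc9)c(Br)c7O[C@H](c8cc(OCc9ccccc9)c(OCc9ccccc9)c(OCc9ccccc9)c8)[C@@H]6O[Si](C)(C)C(C)(C)C)c4O[C@@H]1c8cc(OCc9ccccc9)c(OCc9ccccc9)c(OCc9ccccc9)c8)c8cc(OCc9ccccc9)c(OCc9ccccc9)c(OCc9ccccc9)c8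

F5 | step 15 | F4 without the silyl group (free 3-OH on the top unit) | O=C(O[C@@H]1[C@@H](c2c(OCc9ccccc9)cc(OCc9ccccc9)c3c2O[C@H](c8cc(OCc9ccccc9)c(OCc9ccccc9)c(OCc9ccccc9)c8)[C@H](OCc9ccccc9)C3)c4c(OCc9ccccc9)cc(OCc9ccccc9)c([C@H]6c7c(OCc9ccccc9)cc(OCc9ccccc9)c(Br)c7O[C@H](c8cc(OCc9ccccc9)c(OCc9ccccc9)c(OCc9ccccc9)c8)[C@@H]6O)c4O[C@@H]1c8cc(OCc9ccccc9)c(OCc9ccccc9)c(OCc9ccccc9)c8)c8cc(OCc9ccccc9)c(OCc9ccccc9)c(OCc9ccccc9)c8

F6 | step 11 | (2S,3S)-3-[3,4,5-tris(benzyloxy)phenyl]oxirane-2-carbaldehyde (cis-epoxide) | O=C[C@H]1O[C@H]1c8cc(OCc9ccccc9)c(OCc9ccccc9)c(OCc9ccccc9)c8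

F7 | step 11 | analogue of 7 carrying at C8 of the upper unit hydroxy[(2R,3S)-3-[3,4,5-tris(benzyloxy)phenyl]oxiran-2-yl]methyl in place of bromine (both carbinol epimers) | CC(C)(C)[Si](C)(C)O[C@@H]1[C@@H](c2c(OCc9ccccc9)cc(OCc9ccccc9)c3c2O[C@H](c8cc(OCc9ccccc9)c(OCc9ccccc9)c(OCc9ccccc9)c8)[C@H](OCc9ccccc9)C3)c4c(OCc9ccccc9)cc(OCc9ccccc9)c(C(O)[C@H]6O[C@H]6c8cc(OCc9ccccc9)c(OCc9ccccc9)c(OCc9ccccc9)c8)c4O[C@@H]1c8cc(OCc9ccccc9)c(OCc9ccccc9)c(OCc9ccccc9)c8

F8 | step 9 | (Z)-3-[3,4,5-tris(benzyloxy)phenyl]prop-2-en-1-ol | OC/C=C\c8cc(OCc9ccccc9)c(OCc9ccccc9)c(OCc9ccccc9)c8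

F9 | step 9 | [(2R,3S)-3-[3,4,5-tris(benzyloxy)phenyl]oxiran-2-yl]methanol (cis-epoxide) | OC[C@H]1O[C@H]1c8cc(OCc9ccccc9)c(OCc9ccccc9)c(OCc9ccccc9)c8

F10 | step 9 | (2S,3S)-3-[3,4,5-tris(benzyloxy)phenyl]oxirane-2-carboxylic acid (cis-epoxide) | OC(=O)[C@H]1O[C@H]1c8cc(OCc9ccccc9)c(OCc9ccccc9)c(OCc9ccccc9)c8

F11 | step 10 | potassium (2S,3S)-3-[3,4,5-tris(benzyloxy)phenyl]oxirane-2-carboxylate | [K+].[O-]C(=O)[C@H]1O[C@H]1c8cc(OCc9ccccc9)c(OCc9ccccc9)c(OCc9ccccc9)c8

F0 | step 16 | none | none

A1 | alternative 1 | (5,7,3',4',5'-penta-O-benzyl-epigallocatechin 3-O-(tri-O-benzylgallate))-(4β→8)-(hexa-O-benzyl-epigallocatechin) | O=C(O[C@@H]1[C@@H](c2c(OCc9ccccc9)cc(OCc9ccccc9)c3c2O[C@H](c8cc(OCc9ccccc9)c(OCc9ccccc9)c(OCc9ccccc9)c8)[C@H](OCc9ccccc9)C3)c4c(OCc9ccccc9)cc(OCc9ccccc9)cc4O[C@@H]1c8cc(OCc9ccccc9)c(OCc9ccccc9)c(OCc9ccccc9)c8)c8cc(OCc9ccccc9)c(OCc9ccccc9)c(OCc9ccccc9)c8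

A2 | alternative 1 | diyne: middle-unit flavan gallate bearing at C4 an ethynyl ether O–CH(aryl)–CH(OBn)–CH2–C≡C–OBn (aryl = 3,4,5-tris(benzyloxy)phenyl) | O=C(O[C@@H]1[C@@H](C#CO[C@H](c8cc(OCc9ccccc9)c(OCc9ccccc9)c(OCc9ccccc9)c8)[C@H](OCc9ccccc9)CC#COCc9ccccc9)c4c(OCc9ccccc9)cc(OCc9ccccc9)cc4O[C@@H]1c8cc(OCc9ccccc9)c(OCc9ccccc9)c(OCc9ccccc9)c8)c8cc(OCc9ccccc9)c(OCc9ccccc9)c(OCc9ccccc9)c8

A3 | alternative 1 | benzyloxyacetylene | C#COCc1ccccc1

A4 | alternative 2 | (3-O-TBS-5,7,3',4',5'-penta-O-benzyl-epigallocatechin)-(4β→8)-(hexa-O-benzyl-epigallocatechin) | CC(C)(C)[Si](C)(C)O[C@@H]1[C@@H](c2c(OCc9ccccc9)cc(OCc9ccccc9)c3c2O[C@H](c8cc(OCc9ccccc9)c(OCc9ccccc9)c(OCc9ccccc9)c8)[C@H](OCc9ccccc9)C3)c4c(OCc9ccccc9)cc(OCc9ccccc9)cc4O[C@@H]1c8cc(OCc9ccccc9)c(OCc9ccccc9)c(OCc9ccccc9)c8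

A5 | alternative 2 | seco form of A4: ring C of the middle unit open at O1–C8a, free benzylic hydroxyl at C2, bromine at C8a | CC(C)(C)[Si](C)(C)O[C@@H]([C@H](O)c8cc(OCc9ccccc9)c(OCc9ccccc9)c(OCc9ccccc9)c8)[C@@H](c2c(OCc9ccccc9)cc(OCc9ccccc9)c3c2O[C@H](c8cc(OCc9ccccc9)c(OCc9ccccc9)c(OCc9ccccc9)c8)[C@H](OCc9ccccc9)C3)c4c(OCc9ccccc9)cc(OCc9ccccc9)cc4Br

A6 | alternative 3 | (5,7,3',5'-tetra-O-benzyl-epigallocatechin)-(4β→8)-(hexa-O-benzyl-epigallocatechin), free 3-OH and free 4'-phenol on the upper unit | O[C@@H]1[C@@H](c2c(OCc9ccccc9)cc(OCc9ccccc9)c3c2O[C@H](c8cc(OCc9ccccc9)c(OCc9ccccc9)c(OCc9ccccc9)c8)[C@H](OCc9ccccc9)C3)c4c(OCc9ccccc9)cc(OCc9ccccc9)cc4O[C@@H]1c8cc(OCc9ccccc9)c(O)c(OCc9ccccc9)c8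

A7 | alternative 3 | seco form of A6: ring C of the middle unit open at O1–C2, C2 as the CH2 of a 4-hydroxy-3,5-bis(benzyloxy)benzyl group, free C8a phenol | O[C@@H](Cc8cc(OCc9ccccc9)c(O)c(OCc9ccccc9)c8)[C@@H](c2c(OCc9ccccc9)cc(OCc9ccccc9)c3c2O[C@H](c8cc(OCc9ccccc9)c(OCc9ccccc9)c(OCc9ccccc9)c8)[C@H](OCc9ccccc9)C3)c4c(OCc9ccccc9)cc(OCc9ccccc9)cc4O
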